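## The problem

(+)-Methylphelligrin A (12) is a (2R)-flavanone. Ring A, a phloroglucinol-type benzene, is fused to the pyranone ring C; C2 carries the 4-hydroxyphenyl ring B; and C6 of ring A is joined through one methylene to a fourth ring, the 2-hydroxyphenyl ring D. C2 is the only stereocentre, so nothing in the molecule can direct it and it has to come from a catalyst. Once set it is fragile: a flavanone opens to the 2'-hydroxychalcone by retro-oxa-Michael reaction under base, and as a 4-oxygenated benzylic ether C2 can also ionise under strong acid. Ring A carries three different oxygens (the 5-OH chelated to the C4 carbonyl, the 7-OMe, the ring oxygen O1) and two open, electron-rich carbons, C6 and C8. Only C6 may be benzylated, and ordinary Friedel–Crafts benzylation of such a ring would give both isomers, double alkylation and diarylmethane oligomers. Three free phenols, an enolisable ketone and a methylene flanked by two electron-rich rings exclude strong base, strong oxidants and hot mineral acid late in the route. The feature that allows a short synthesis is that C6 lies ortho to the free 5-hydroxyl, between O5 and O7 and para to O1. O5 can be esterified to boron, and the boron can carry an aromatic aldehyde onto C6, whereas C8 is flanked only by ether oxygens. The carbinol carbon introduced this way is doubly benzylic and ortho to a phenol, so it can be reduced to the methylene through the ring-A ortho-quinone methide (C5=O, C6=CH–aryl) without involving C2.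

## Retrosynthesis

**12 ⇒ 11.** The two O–CH2Ph bonds are cut. The ring-B and ring-D phenols must be masked during the C6 functionalisation so that only O5 can bind boron. Benzyl serves for both and leaves in one neutral operation that touches neither the 7-methyl ether nor the 5-hydroxyl. Methyl ethers would demand a selective demethylation beside the 7-OMe, and silyl ethers would not survive the Lewis acid used earlier. Compound 11 is the full skeleton; the forward step only has to spare the C2–O1 bond and the ketone.

**11 ⇒ 9.** The C6 methylene is traced back to a carbinol carbon at the aldehyde oxidation level, held as the cyclic phenylboronate 9. In the forward sense its C–O bond is ionised to the ortho-quinone methide 10 and replaced by hydride. Going through the aldehyde level, rather than using a benzyl halide or alcohol directly, makes a templated and therefore regiospecific C–C bond formation available. The reduction must ionise the doubly benzylic carbon in preference to C2–O1 and must leave the chelated ketone alone.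

**9 ⇒ 5 + 6 + 7.** This is the key cut: the C6–CH bond together with the two B–O bonds of the dioxaborin. The neighbouring cuts are less attractive. Cutting the CH2–ring D bond would need a 6-formyl or 6-halomethyl flavanone, whose preparation poses the same C6/C8 question without a directing group. Building ring A around the benzyl arm would lengthen the route severalfold. Here the precursors are a simple flavanone (5) and two catalogue compounds, 2-(benzyloxy)benzaldehyde (6) and phenylboronic acid (7), joined through the boronate 8. The forward reaction must be ortho-specific and must not erode C2 under hot weak acid.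

**5 ⇒ 3 + 4.** The C2–aryl bond is cut. This turns the stereochemical problem into a catalytic asymmetric conjugate addition of 4-(benzyloxy)phenylboronic acid (4) to the flat, achiral chromone 3. The chalcone alternative would give a racemate or require an asymmetric oxa-Michael closure that is poorly developed for unactivated chalcones. The catalyst must tolerate the chelated phenol and deliver the R configuration.

**3 ⇒ 1.** O1–C2 and C2–C3 are cut, the one carbon coming from a formamide acetal through enaminone 2. The acetophenone 1 is symmetric, so whichever hydroxyl closes the ring the same chromone results, the other hydroxyl becomes the 5-OH, and the 7-methoxyl is in place from the start.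

## Roads not taken

**Alternative 1:** Aryne insertion into a chiral β-silyloxy acid.
- **Cut and key step:** Ring A is detached from ring C at C4a–C4 and C8a–O1. Fluoride would release an aryne from the silylaryl triflate A3 (3-[2-(benzyloxy)benzyl]-2,4-dimethoxy-6-(trimethylsilyl)phenyl triflate). The carboxylate of A2 ((S)-3-[4-(benzyloxy)phenyl]-3-(tert-butyldimethylsilyloxy)propanoic acid) would add at the aryne carbon remote from the flanking methoxyl, and the aryl anion would take the acyl group. The product is the ortho-hydroxyaryl ketone A1 ((S)-1-{3-[2-(benzyloxy)benzyl]-6-hydroxy-2,4-dimethoxyphenyl}-3-[4-(benzyloxy)phenyl]-3-(tert-butyldimethylsilyloxy)propan-1-one). Desilylation, Mitsunobu closure of O1–C2 with inversion, chelation-directed 5-O-demethylation and debenzylation would lead to 12.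
- **Merits:** Ring A arrives fully substituted, so the C6/C8 question never arises late. The methoxyl next to the aryne steers the addition the right way. The carbinol centre is made on a simple acyclic acid, and C2 is never exposed to hot acid.
- **Weak points:** A3 is a hexasubstituted benzene whose preparation contains the whole ring-A problem, including a benzylation between two oxygens. The β-silyloxy acid can eliminate to the cinnamate under basic fluoride. The Mitsunobu inversion at a 4-alkoxybenzylic carbinol is prone to ionisation and loss of enantiopurity. An extra demethylation is needed.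
- **Comparison:** In regiochemical certainty at C6 this road is better. The chosen plan sets against it the covalent boron tether, a catalytic stereocentre and five steps against well over ten.

**Alternative 2:** Benzyne–aldehyde union to create the 2-hydroxybenzyl arm.
- **Cut and key step:** Ring D's C–OH bond and its bond to the methylene carbon are cut, so ring D arrives as benzyne from A6 (2-(trimethylsilyl)phenyl triflate). Benzyne would add across the C=O of the 6-formylflavanone A5 ((R)-2-[4-(benzyloxy)phenyl]-5,7-dimethoxy-4-oxochroman-6-carbaldehyde). The benzoxete would open to a ring-D ortho-quinone methide, and a dihydropyridine hydride donor would reduce it in the flask to A4 ((R)-2-[4-(benzyloxy)phenyl]-6-(2-hydroxybenzyl)-5,7-dimethoxychroman-4-one).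
- **Merits:** The ring-D phenol appears free, so one protecting group fewer is needed. The aryne precursor is cheap, and the step runs at ambient temperature.
- **Weak points:** A5 needs a formyl group at C6 rather than C8 on a ring whose 5-oxygen is methylated, so the regiochemical problem is moved, not solved. The quinone methide is normally captured by a second benzyne to give xanthenes, and the hydride donor must outrun this. Basic fluoride threatens C2 through retro-oxa-Michael opening. A selective 5-O-demethylation remains.
- **Comparison:** This road is leaner in protecting groups on ring D and milder in temperature. The chosen plan answers with a position fixed by the O5–boron tether, an acidic rather than basic quinone methide step, and no late demethylation.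

**Alternative 3:** Alkoxy ortho-quinone methide cycloaddition with a styrene.
- **Cut and key step:** Ring C is cut at O1–C2 and C3–C4. A chiral N-triflylphosphoramide would ionise the acetal A8 (4-[2-(benzyloxy)benzyl]-2-(dimethoxymethyl)-3,5-dimethoxyphenol) to a methoxy ortho-quinone methide. This would add A9 (4-(benzyloxy)styrene) in a [4+2] sense to give the flavan A7 ((2R,4R)-cis-6-[2-(benzyloxy)benzyl]-2-[4-(benzyloxy)phenyl]-4,5,7-trimethoxychroman).
- **Merits:** Ring C and C2 are made in one metal-free asymmetric step. At that stage C2 is not β to a ketone and cannot racemise by ring opening.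
- **Weak points:** C4 is at the wrong oxidation level. The 4-methoxyl must be hydrolysed and oxidised to the ketone in a molecule whose diarylmethane CH2 is itself easily oxidised. A second stereocentre is made only to be destroyed. A8 again needs the benzyl arm installed on a crowded ring beforehand, and a 5-O-demethylation follows.
- **Comparison:** In configurational safety of C2 through the sequence this road is the better one. The chosen plan offers the correct oxidation state throughout and a much shorter route, and checks C2 integrity after the two acidic steps.

Key step: step 3

Assumption: the (S)-pyridine-oxazoline ligand is taken to deliver the aryl group to the chromone face that gives the (2R)-flavanone, as its facial model for cyclic enones predicts; if the sense proves opposite, the equally available (R)-ligand is used with no other change.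

## Route

Step 1
Reactants: 1 2',6'-dihydroxy-4'-methoxyacetophenone
Product: 3 5-hydroxy-7-methoxy-4H-chromen-4-one (5-hydroxy-7-methoxychromone), via enaminone 2 (not isolated)
Conditions: Me2NCH(OMe)2 (1.5 equiv), toluene, 80 °C; evaporate; conc. HCl, CH2Cl2, 40 °C
Reagents that add atoms: N,N-dimethylformamide dimethyl acetal, COC(OC)N(C)C
Why: Enaminone route to 3-unsubstituted chromones: the methyl ketone condenses with the amide acetal, then acid drives oxa-Michael addition of a phenol and loss of dimethylamine. The two hydroxyls of 1 are equivalent, so one chromone results, and moderate temperature with a small excess of acetal limits O-methylation.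

Step 2
Reactants: 3 5-hydroxy-7-methoxychromone; 4 4-(benzyloxy)phenylboronic acid
Product: 5 (R)-2-[4-(benzyloxy)phenyl]-5-hydroxy-7-methoxychroman-4-one
Conditions: Pd(OCOCF3)2 (5 mol%), (S)-4-tert-butyl-2-(pyridin-2-yl)-4,5-dihydrooxazole [(S)-t-BuPyOx] (6 mol%), NH4PF6 (30 mol%), H2O (5 equiv), ClCH2CH2Cl, 60 °C
Reagents that add atoms: none
Why: Palladium-catalysed asymmetric conjugate addition of an arylboronic acid to a chromone with a cationic divalent palladium pyridine-oxazoline catalyst: transmetalation, face-selective insertion of C2=C3 into the Pd–aryl bond, and protonolysis of the palladium enolate by water. The tert-butyl group of the ligand selects the enone face and so sets C2 as R; the system tolerates air, water and phenols.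

Step 3
Reactants: 5 (R)-2-[4-(benzyloxy)phenyl]-5-hydroxy-7-methoxychroman-4-one; 6 2-(benzyloxy)benzaldehyde; 7 phenylboronic acid
Product: 9 dioxaborin: flavanone 5 bridged from O5 to C6 by –B(Ph)–O–CH[2-(benzyloxy)phenyl]– (a 2-phenyl-4H-1,3,2-benzodioxaborin ring on ring A; 2R; both epimers at the new carbinol carbon), via aryl hydrogen phenylboronate 8 (not isolated)
Conditions: PhB(OH)2 (1.3 equiv), aldehyde 6 (1.3 equiv), EtCO2H (0.3 equiv), toluene, reflux, Dean–Stark; evaporate, triturate (no silica)
Reagents that add atoms: none
Why: Boronic acid-templated ortho-specific hydroxyalkylation of a phenol with an aldehyde; the closest known reaction is the phenylboronic acid/carboxylic acid condensation of phenols and alkoxyphenols with aromatic aldehydes to give 2-phenyl-4H-1,3,2-benzodioxaborins. Azeotropic esterification of O5 gives boronate 8; aldehyde 6 binds the trigonal boron and its carbonyl carbon is delivered to C6 through a six-membered transition state (O5–B–O=C···C6=C5), after which tautomerisation restores the aromatic ring. The one ring formed, the dioxaborin, closes by condensation of the remaining B–OH with the new benzylic hydroxyl, a six-membered cyclic boronate esterification driven by removal of water. The new carbinol centre is not controlled and both epimers are expected, which does not matter because it becomes CH2 in step 4; C2 is not a reacting centre. The step needs C6 over C8 and mono-addition over diarylmethane formation: the O5–B tether reaches only C6, while C8 is flanked by the ether oxygens O1 and O7 that cannot bind boron, and C6 is also the most electron-rich carbon (ortho to O5 and O7, para to O1). The benzyl ethers on ring B and on the aldehyde keep those phenols from competing for boron, and the cyclic boronate caps the benzylic alcohol so that no quinone methide forms early and no second molecule of 5 is alkylated. Weak acid in a non-polar solvent is chosen to spare C2 and the benzyl ethers.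

Step 4
Reactants: 9 dioxaborin
Product: 11 (R)-6-[2-(benzyloxy)benzyl]-2-[4-(benzyloxy)phenyl]-5-hydroxy-7-methoxychroman-4-one, via ortho-quinone methide 10 (not isolated)
Conditions: Et3SiH (3 equiv), BF3·OEt2 (2 equiv), CH2Cl2, −40 → 0 °C; then MeOH, aq NaHCO3
Reagents that add atoms: none
Why: Lewis acid–silane reduction (ionic hydrogenation) of a 2-phenyl-4H-1,3,2-benzodioxaborin: BF3 acts as promoter and ionises the doubly benzylic C–O bond to the ring-A ortho-quinone methide 10, which takes hydride from Et3SiH at the exocyclic carbon and rearomatises to the 5-phenol. The epimeric carbinol centre becomes CH2, and low temperature should keep the chelated C4 ketone and the C2–O1 bond untouched; methanol on work-up frees the phenol from boron.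

Step 5
Reactants: 11 (R)-6-[2-(benzyloxy)benzyl]-2-[4-(benzyloxy)phenyl]-5-hydroxy-7-methoxychroman-4-one
Product: 12 (+)-methylphelligrin A [(R)-5-hydroxy-6-(2-hydroxybenzyl)-2-(4-hydroxyphenyl)-7-methoxychroman-4-one]
Conditions: H2 (1 atm), palladium on carbon (10% Pd), EtOAc–MeOH, rt
Reagents that add atoms: none
Why: Catalytic hydrogenolysis of aryl benzyl ethers; both benzyl groups should leave as toluene at balloon pressure and room temperature. Under these conditions the ketone, the diarylmethane and the C2–O1 bond of flavanones are normally retained, and C2 is not touched.

## Compound list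

1 | 2',6'-dihydroxy-4'-methoxyacetophenone | COc1cc(O)c(C(C)=O)c(O)c1 | starting material
2 | (E)-1-(2,6-dihydroxy-4-methoxyphenyl)-3-(dimethylamino)prop-2-en-1-one (enaminone, formed and consumed in the flask) | COc1cc(O)c(C(=O)/C=C/N(C)C)c(O)c1 | intermediate
3 | 5-hydroxy-7-methoxy-4H-chromen-4-one | COc1cc(O)c2c(=O)ccoc2c1 | intermediate
4 | 4-(benzyloxy)phenylboronic acid | OB(O)c1ccc(OCc2ccccc2)cc1 | starting material
5 | (R)-2-[4-(benzyloxy)phenyl]-5-hydroxy-7-methoxychroman-4-one | COc1cc2c(c(O)c1)C(=O)C[C@H](c1ccc(OCc3ccccc3)cc1)O2 | intermediate
6 | 2-(benzyloxy)benzaldehyde | O=Cc1ccccc1OCc1ccccc1 | starting material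
7 | phenylboronic acid | OB(O)c1ccccc1 | starting material
8 | (2R)-2-[4-(benzyloxy)phenyl]-7-methoxy-4-oxochroman-5-yl hydrogen phenylboronate (formed and consumed in the flask) | COc1cc2c(c(OB(O)c3ccccc3)c1)C(=O)C[C@H](c1ccc(OCc3ccccc3)cc1)O2 | intermediate
9 | dioxaborin: (2R)-2-[4-(benzyloxy)phenyl]-7-methoxychroman-4-one with O5 and C6 bridged by –B(Ph)–O–CH[2-(benzyloxy)phenyl]–, both epimers at the carbinol carbon | COc1cc2c(c3c1C(c1ccccc1OCc1ccccc1)OB(c1ccccc1)O3)C(=O)C[C@H](c1ccc(OCc4ccccc4)cc1)O2 | intermediate
10 | ring-A ortho-quinone methide: (2R)-6-[2-(benzyloxy)benzylidene]-2-[4-(benzyloxy)phenyl]-7-methoxy-2,3-dihydrochromene-4,5-dione (formed and consumed in the flask) | COC1=CC2=C(C(=O)C1=Cc1ccccc1OCc1ccccc1)C(=O)C[C@H](c1ccc(OCc3ccccc3)cc1)O2 | intermediate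
11 | (R)-6-[2-(benzyloxy)benzyl]-2-[4-(benzyloxy)phenyl]-5-hydroxy-7-methoxychroman-4-one | COc1cc2c(c(O)c1Cc1ccccc1OCc1ccccc1)C(=O)C[C@H](c1ccc(OCc3ccccc3)cc1)O2 | intermediate
12 | (+)-methylphelligrin A, (R)-5-hydroxy-6-(2-hydroxybenzyl)-2-(4-hydroxyphenyl)-7-methoxychroman-4-one | COc1cc2c(c(O)c1Cc1ccccc1O)C(=O)C[C@H](c1ccc(O)cc1)O2 | target

## Step count and risks

Total steps: 5. Longest linear sequence: 5 steps (1 → 3 → 5 → 9 → 11 → 12); compounds 4, 6 and 7 are purchased.

**Step 3 (key step).**
- Risk: the ortho-delivery may stall. The 5-O–boron ester can close a six-membered chelate with the C4 carbonyl, and a tetracoordinate boron cannot bind the aldehyde; the acyl group also lowers the nucleophilicity of C6. The closest precedents are simple and alkoxy-substituted phenols without such a chelate. The prolonged heating with acid then needed would invite erosion of configuration at C2 through reversible opening to the chalcone, and aldol condensation at C3.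
- Fallback (from 5, rejoining at 11): the free 5-hydroxyl is used to direct halogenation instead. Iodination with benzyltrimethylammonium dichloroiodate and CaCO3 in CH2Cl2–MeOH, which in 5-hydroxy-7-alkoxyflavonoids goes ortho to the free hydroxyl, should give (R)-2-[4-(benzyloxy)phenyl]-5-hydroxy-6-iodo-7-methoxychroman-4-one F1. Base-free Negishi coupling of F1 with [2-(benzyloxy)benzyl]zinc bromide F2 under Pd(OAc)2/SPhos in THF should then form the C6–CH2 bond directly and give 11, making step 4 unnecessary. F2 is made from purchased 2-(benzyloxy)benzyl bromide (BrCc1ccccc1OCc1ccccc1), zinc dust and LiCl in THF, with one extra equivalent to allow for the acidic phenol.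

**Step 2.**
- Risk: slow insertion of the electron-rich, chelated chromone, so that protodeboronation of the electron-rich boronic acid and decomposition of the catalyst to palladium metal outrun the addition; or lower facial selectivity than with the parent chromone.
- Fallback (from 3, rejoining at 5): the phenol is masked as an electron-withdrawing ester. Acetylation (Ac2O, pyridine, DMAP) should give 7-methoxy-4-oxo-4H-chromen-5-yl acetate F3, a better acceptor without an acidic proton. The same conjugate addition should give (R)-2-[4-(benzyloxy)phenyl]-7-methoxy-4-oxochroman-5-yl acetate F4. Acid-catalysed methanolysis (HCl generated from AcCl in MeOH, room temperature) should then release 5 without the base that would open ring C.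

**Step 4.**
- Risk: over-reduction of the C4 carbonyl by ionic hydrogenation, or Lewis-acid ionisation of the C2–O1 bond, which would erode the configuration at C2 or open ring C reductively.
- Fallback (from 9, rejoining at 12): no Lewis acid and no silane. Transesterification of the boronate with propane-1,3-diol in THF at room temperature should free (2R)-6-{[2-(benzyloxy)phenyl](hydroxy)methyl}-2-[4-(benzyloxy)phenyl]-5-hydroxy-7-methoxychroman-4-one F5 (both carbinol epimers). Hydrogenation of F5 over palladium on carbon in EtOAc–MeOH with a trace of AcOH should remove the diarylmethanol hydroxyl and both benzyl ethers in one operation and give 12.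

**Step 5.**
- Risk: hydrogenolytic cleavage of the benzylic C2–O1 bond (opening to the dihydrochalcone) in competition with O-debenzylation, because C2 carries an electron-rich aryl group.
- Fallback (from 11 directly to 12): non-reductive debenzylation with BCl3 and pentamethylbenzene as cation scavenger in CH2Cl2 at −78 °C. This cleaves aryl benzyl ethers but not the unchelated 7-methyl ether at that temperature; no new intermediate is formed.

## Further compounds

F1 | step 3 | (R)-2-[4-(benzyloxy)phenyl]-5-hydroxy-6-iodo-7-methoxychroman-4-one | COc1cc2c(c(O)c1I)C(=O)C[C@H](c1ccc(OCc3ccccc3)cc1)O2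
F2 | step 3 | [2-(benzyloxy)benzyl]zinc bromide | Br[Zn]Cc1ccccc1OCc1ccccc1
F3 | step 2 | 7-methoxy-4-oxo-4H-chromen-5-yl acetate | CC(=O)Oc1cc(OC)cc2occc(=O)c12
F4 | step 2 | (R)-2-[4-(benzyloxy)phenyl]-7-methoxy-4-oxochroman-5-yl acetate | CC(=O)Oc1cc(OC)cc2c1C(=O)C[C@H](c1ccc(OCc3ccccc3)cc1)O2
F5 | step 4 | (2R)-6-{[2-(benzyloxy)phenyl](hydroxy)methyl}-2-[4-(benzyloxy)phenyl]-5-hydroxy-7-methoxychroman-4-one, both carbinol epimers | COc1cc2c(c(O)c1C(O)c1ccccc1OCc1ccccc1)C(=O)C[C@H](c1ccc(OCc3ccccc3)cc1)O2
F0 | step 5 | none | none
A1 | alternative 1 | (S)-1-{3-[2-(benzyloxy)benzyl]-6-hydroxy-2,4-dimethoxyphenyl}-3-[4-(benzyloxy)phenyl]-3-(tert-butyldimethylsilyloxy)propan-1-one | COc1cc(O)c(c(OC)c1Cc1ccccc1OCc1ccccc1)C(=O)C[C@@H](c1ccc(OCc2ccccc2)cc1)O[Si](C)(C)C(C)(C)C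
A2 | alternative 1 | (S)-3-[4-(benzyloxy)phenyl]-3-(tert-butyldimethylsilyloxy)propanoic acid | OC(=O)C[C@@H](c1ccc(OCc2ccccc2)cc1)O[Si](C)(C)C(C)(C)C
A3 | alternative 1 | 3-[2-(benzyloxy)benzyl]-2,4-dimethoxy-6-(trimethylsilyl)phenyl trifluoromethanesulfonate | COc1cc([Si](C)(C)C)c(OS(=O)(=O)C(F)(F)F)c(OC)c1Cc1ccccc1OCc1ccccc1
A4 | alternative 2 | (R)-2-[4-(benzyloxy)phenyl]-6-(2-hydroxybenzyl)-5,7-dimethoxychroman-4-one | COc1cc2c(c(OC)c1Cc1ccccc1O)C(=O)C[C@H](c1ccc(OCc3ccccc3)cc1)O2
A5 | alternative 2 | (R)-2-[4-(benzyloxy)phenyl]-5,7-dimethoxy-4-oxochroman-6-carbaldehyde | COc1cc2c(c(OC)c1C=O)C(=O)C[C@H](c1ccc(OCc3ccccc3)cc1)O2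
A6 | alternative 2 | 2-(trimethylsilyl)phenyl trifluoromethanesulfonate | C[Si](C)(C)c1ccccc1OS(=O)(=O)C(F)(F)F
A7 | alternative 3 | (2R,4R)-cis-6-[2-(benzyloxy)benzyl]-2-[4-(benzyloxy)phenyl]-4,5,7-trimethoxychroman | COc1cc2c(c(OC)c1Cc1ccccc1OCc1ccccc1)[C@H](OC)C[C@H](c1ccc(OCc3ccccc3)cc1)O2
A8 | alternative 3 | 4-[2-(benzyloxy)benzyl]-2-(dimethoxymethyl)-3,5-dimethoxyphenol | COc1cc(O)c(C(OC)OC)c(OC)c1Cc1ccccc1OCc1ccccc1
A9 | alternative 3 | 4-(benzyloxy)styrene | C=Cc1ccc(OCc2ccccc2)cc1
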